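**Retrosynthetic overview**

- Numbering: ring B is C5(H, isopropenyl)–C6H2–C7(=O)–C8=C9–C10(CH3, ester arm C1–C3); ring C is the quinone C8–C9–C11(=O)–C12(OH)–C13(iPr)–C14(=O). The target is (5S,10S), with isopropenyl cis to the C10 methyl and trans to the ester arm.
- The strategy rests on ring C: its four carbons C11–C14 are a squarate unit set between C9 and C8 of a ring B alkene. C9–C11 comes from vinyllithium addition to a cyclobutenedione, and C8–C14 from thermal ring expansion of the resulting 4-cyclohexenyl-4-hydroxycyclobutenone.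
- Ring B is present from the start (2-methylcyclohexenone). C5 and C10 are set together by asymmetric conjugate addition of isopropenyl and trans allylation of the enolate; the allyl group becomes the C1–C3 arm and a Shapiro reaction turns C9 into the vinyllithium.
- Ring C is formed second, as a hydroquinone. The endgame methylates it, oxidises benzylic C7, converts the silyl ether into the methyl ester, unveils the quinone with (NH4)2Ce(NO3)6 and frees the C12 hydroxyl with BCl3.

Key step: step 7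

Assumption: one enantiomer of the copper–diphosphine catalyst of step 1 is taken to deliver isopropenyl to the enone face that gives (3S) in ketone 5; the ligand enantiomer is chosen by a test run.

**Route**

Step 1
Reactants: 1 2-methylcyclohex-2-en-1-one; 2 isopropenylmagnesium bromide; 3 allyl bromide
Product: 5 (2S,3S)-2-allyl-2-methyl-3-(prop-1-en-2-yl)cyclohexan-1-one, via magnesium enolate 4 (not isolated)
Conditions: CuBr·SMe2 (5 mol %), 1-[2-(diphenylphosphino)ferrocenyl]ethyldicyclohexylphosphine (Josiphos, 6 mol %, enantiomer as required for 5), t-BuOMe, −78 °C; then 3, DMPU, THF, −78 → 0 °C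
Reagents that add atoms: none
Why: Copper-catalysed asymmetric conjugate addition of the Grignard reagent to the α-methyl enone sets C5 under control of the chiral diphosphine on copper, and the regiodefined enolate 4 is allylated on the face anti to the new isopropenyl group, which sets quaternary C10 with allyl trans to isopropenyl (tandem conjugate addition–enolate alkylation).

Step 2
Reactants: 5 (2S,3S)-2-allyl-2-methyl-3-(prop-1-en-2-yl)cyclohexan-1-one
Product: 7 (2S,3S)-2-(3-hydroxypropyl)-2-methyl-3-(prop-1-en-2-yl)cyclohexan-1-one, via trialkylborane 6 (not isolated)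
Conditions: (Me2CHCHMe)2BH [from BH3·SMe2 + 2-methylbut-2-ene], THF, 0 °C; then NaOH, H2O2, 0 °C → rt
Reagents that add atoms: hydrogen peroxide, OO
Why: Anti-Markovnikov hydroboration–oxidation with the bulky disiamylborane should select the monosubstituted allyl alkene over the 1,1-disubstituted isopropenyl group and the hindered ketone, leaving both stereocentres untouched.

Step 3
Reactants: 7 (2S,3S)-2-(3-hydroxypropyl)-2-methyl-3-(prop-1-en-2-yl)cyclohexan-1-one
Product: 8 (2S,3S)-2-[3-(tert-butyldimethylsilyloxy)propyl]-2-methyl-3-(prop-1-en-2-yl)cyclohexan-1-one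
Conditions: TBSCl, imidazole, CH2Cl2, rt
Reagents that add atoms: tert-butyldimethylsilyl chloride, CC(C)(C)[Si](C)(C)Cl
Why: Imidazole-promoted silylation of the primary alcohol masks it for the organolithium steps that follow.

Step 4
Reactants: 8 (2S,3S)-2-[3-(tert-butyldimethylsilyloxy)propyl]-2-methyl-3-(prop-1-en-2-yl)cyclohexan-1-one
Product: 9 N'-[(1E,2S,3S)-2-[3-(tert-butyldimethylsilyloxy)propyl]-2-methyl-3-(prop-1-en-2-yl)cyclohexylidene]-2,4,6-triisopropylbenzenesulfonohydrazide
Conditions: TrisNHNH2, PPTS (cat.), THF, rt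
Reagents that add atoms: 2,4,6-triisopropylbenzenesulfonohydrazide, CC(C)c1cc(C(C)C)c(S(=O)(=O)NN)c(C(C)C)c1
Why: Condensation of the ketone with the arylsulfonylhydrazide gives the trisylhydrazone, whose N–N bond should settle anti to quaternary C10 and syn to the C8 methylene that the Shapiro reaction deprotonates.

Step 5
Reactants: 10 diisopropyl squarate; 11 isopropylmagnesium chloride
Product: 13 3-isopropoxy-4-isopropylcyclobut-3-ene-1,2-dione, via hydroxycyclobutenone adduct 12 (not isolated)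
Conditions: THF, −78 °C; aq. NH4Cl; then HCl (12 M, cat.), CH2Cl2, rt
Reagents that add atoms: none
Why: 1,2-Addition of the Grignard reagent to one squarate carbonyl followed by acid-promoted loss of isopropanol from adduct 12 is the standard route from squarate esters to 3-alkyl-4-alkoxycyclobutenediones.

Step 6
Reactants: 9 the trisylhydrazone; 13 3-isopropoxy-4-isopropylcyclobut-3-ene-1,2-dione
Product: 15 4-hydroxy-3-isopropoxy-2-isopropyl-4-[(5S,6S)-6-[3-(tert-butyldimethylsilyloxy)propyl]-6-methyl-5-(prop-1-en-2-yl)cyclohex-1-en-1-yl]cyclobut-2-en-1-one (both carbinol epimers), via vinyllithium 14 (not isolated)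
Conditions: n-BuLi (2.2 equiv), THF, −78 → 0 °C; then 13, −78 °C; aq. NH4Cl
Reagents that add atoms: none
Why: The Shapiro reaction (double deprotonation, loss of sulfinate and N2) gives the C9 vinyllithium regiospecifically because only C8 carries α-hydrogens, and it adds 1,2 to the ketone-like carbonyl of 13 next to the isopropoxy carbon (the other carbonyl is a vinylogous ester), which fixes the substitution pattern of ring C.

Step 7
Reactants: 15 4-hydroxy-3-isopropoxy-2-isopropyl-4-(cyclohexenyl)cyclobut-2-en-1-one (both carbinol epimers)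
Product: 18 (7S,8S)-8-[3-(tert-butyldimethylsilyloxy)propyl]-2-isopropoxy-3-isopropyl-8-methyl-7-(prop-1-en-2-yl)-5,6,7,8-tetrahydronaphthalene-1,4-diol, via dienylketene 16 (not isolated), via cyclohexadienone 17 (not isolated)
Conditions: toluene (degassed), 110 °C, Ar
Reagents that add atoms: none
Why: Heating opens the cyclobutenone by a conrotatory 4π-electrocyclic reaction in which the donor hydroxyl rotates outward, so the cyclohexenyl group turns inward and lies next to the ketene in the (Z)-dienylketene 16. Ring C (six-membered) then closes by 6π-electrocyclisation, ketene carbon C14 bonding to C8 of the ring B alkene to give cyclohexadienone 17, and enolisation with loss of the C8 hydrogen aromatises it to hydroquinone 18. The closest known reaction type is the Moore rearrangement of 4-alkenyl- and 4-aryl-4-hydroxycyclobutenones derived from squarate esters. No lasting stereocentre is formed: C8 is sp3 only in 17, the carbinol carbon becomes sp2 so both epimers of 15 converge, and C5 and C10 are remote sp3 spectators. The step needs the right regiochemistry of ring C (isopropoxy carbon C12 beside C11, isopropyl carbon C13 beside C14), already secured by the site of addition in step 6, and inward rotation of the alkenyl group, secured by the outward preference of the hydroxyl; C8 carries the hydrogen needed for the final tautomerisation.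

Step 8
Reactants: 18 the hydroquinone
Product: 19 tert-butyl{3-[(1S,2S)-7-isopropoxy-6-isopropyl-5,8-dimethoxy-1-methyl-2-(prop-1-en-2-yl)-1,2,3,4-tetrahydronaphthalen-1-yl]propoxy}dimethylsilane
Conditions: NaH, MeI, DMF, 0 °C → rt, Ar
Reagents that add atoms: iodomethane, CI
Why: Williamson O-methylation of both phenoxides protects the air-sensitive hydroquinone and leaves an electron-rich arene suited to benzylic oxidation.

Step 9
Reactants: 19 the dimethyl ether
Product: 21 (3S,4S)-4-[3-(tert-butyldimethylsilyloxy)propyl]-6-isopropoxy-7-isopropyl-5,8-dimethoxy-4-methyl-3-(prop-1-en-2-yl)-3,4-dihydronaphthalen-1(2H)-one, via benzylic alcohol 20 (not isolated)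
Conditions: DDQ (3 equiv), aq. 1,4-dioxane, rt
Reagents that add atoms: water, O
Why: DDQ benzylic oxidation: hydride abstraction from C7, the only benzylic carbon bearing hydrogen and activated by the ortho methoxy and para isopropoxy groups, gives a cation that water traps, and alcohol 20 is oxidised on to the aryl ketone; any loss of the silyl ether here would only anticipate step 10.

Step 10
Reactants: 21 the C7 ketone silyl ether
Product: 22 (3S,4S)-4-(3-hydroxypropyl)-6-isopropoxy-7-isopropyl-5,8-dimethoxy-4-methyl-3-(prop-1-en-2-yl)-3,4-dihydronaphthalen-1(2H)-one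
Conditions: HF·pyridine, pyridine, THF, 0 °C → rt
Reagents that add atoms: none
Why: Fluoride-driven desilylation of the primary silyl ether, buffered with pyridine so that the isopropenyl group and the aryl ethers are not touched.

Step 11
Reactants: 22 the primary alcohol
Product: 24 3-[(1S,2S)-7-isopropoxy-6-isopropyl-5,8-dimethoxy-1-methyl-4-oxo-2-(prop-1-en-2-yl)-1,2,3,4-tetrahydronaphthalen-1-yl]propanoic acid, via aldehyde 23 (not isolated)
Conditions: TEMPO (cat.), PhI(OAc)2 (2.2 equiv), MeCN/H2O, rt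
Reagents that add atoms: water, O
Why: Oxoammonium-catalysed (TEMPO) oxidation of the primary alcohol runs through the aldehyde and its hydrate to the carboxylic acid, with PhI(OAc)2 as terminal oxidant.

Step 12
Reactants: 24 the carboxylic acid
Product: 25 methyl 3-[(1S,2S)-7-isopropoxy-6-isopropyl-5,8-dimethoxy-1-methyl-4-oxo-2-(prop-1-en-2-yl)-1,2,3,4-tetrahydronaphthalen-1-yl]propanoate
Conditions: MeI, K2CO3, DMF, rt
Reagents that add atoms: iodomethane, CI
Why: SN2 O-alkylation of the carboxylate; carbonate is too weak a base to alkylate the aryl ketone at C6.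

Step 13
Reactants: 25 the keto ester
Product: 26 methyl 3-[(1S,2S)-7-isopropoxy-6-isopropyl-1-methyl-4,5,8-trioxo-2-(prop-1-en-2-yl)-1,2,3,4,5,8-hexahydronaphthalen-1-yl]propanoate
Conditions: (NH4)2Ce(NO3)6 (2.5 equiv), MeCN/H2O, 0 °C
Reagents that add atoms: water, O
Why: Oxidative demethylation of the para-dimethoxyarene by tetravalent cerium: two one-electron oxidations with attack of water at C11 and C14 and loss of methanol give the para-quinone, the C12 isopropyl ether surviving as a vinylogous ester.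

Step 14
Reactants: 26 the isopropoxyquinone
Product: 27 methyl 3-[(1S,2S)-7-hydroxy-6-isopropyl-1-methyl-4,5,8-trioxo-2-(prop-1-en-2-yl)-1,2,3,4,5,8-hexahydronaphthalen-1-yl]propanoate (CNP0308749.1)
Conditions: BCl3, CH2Cl2, −78 °C; then H2O
Reagents that add atoms: none
Why: Lewis acid ether cleavage: BCl3 chelated between the C11 carbonyl and the C12 ether oxygen delivers chloride to the secondary isopropyl carbon at low temperature, which frees the hydroxyquinone while the methyl ester, the C7 ketone and the isopropenyl group should survive.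

**Compound list**

1 | 2-methylcyclohex-2-en-1-one | CC1=CCCCC1=O | starting material
2 | isopropenylmagnesium bromide | C=C(C)[Mg]Br | starting material
3 | allyl bromide | C=CCBr | starting material
4 | bromomagnesium (S)-2-methyl-3-(prop-1-en-2-yl)cyclohex-1-en-1-olate | C=C(C)[C@@H]1CCCC(O[Mg]Br)=C1C | intermediate
5 | (2S,3S)-2-allyl-2-methyl-3-(prop-1-en-2-yl)cyclohexan-1-one | C=C(C)[C@@H]1CCCC(=O)[C@@]1(C)CC=C | intermediate
6 | {3-[(1S,6S)-1-methyl-2-oxo-6-(prop-1-en-2-yl)cyclohexyl]propyl}bis(3-methylbutan-2-yl)borane | C=C(C)[C@@H]1CCCC(=O)[C@@]1(C)CCCB(C(C)C(C)C)C(C)C(C)C | intermediate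
7 | (2S,3S)-2-(3-hydroxypropyl)-2-methyl-3-(prop-1-en-2-yl)cyclohexan-1-one | C=C(C)[C@@H]1CCCC(=O)[C@@]1(C)CCCO | intermediate
8 | (2S,3S)-2-[3-(tert-butyldimethylsilyloxy)propyl]-2-methyl-3-(prop-1-en-2-yl)cyclohexan-1-one | C=C(C)[C@@H]1CCCC(=O)[C@@]1(C)CCCO[Si](C)(C)C(C)(C)C | intermediate
9 | N'-[(1E,2S,3S)-2-[3-(tert-butyldimethylsilyloxy)propyl]-2-methyl-3-(prop-1-en-2-yl)cyclohexylidene]-2,4,6-triisopropylbenzenesulfonohydrazide | C=C(C)[C@@H]1CCC/C(=N\NS(=O)(=O)c2c(C(C)C)cc(C(C)C)cc2C(C)C)[C@@]1(C)CCCO[Si](C)(C)C(C)(C)C | intermediate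
10 | diisopropyl squarate (3,4-diisopropoxycyclobut-3-ene-1,2-dione) | CC(C)OC1=C(OC(C)C)C(=O)C1=O | starting material
11 | isopropylmagnesium chloride | CC(C)[Mg]Cl | starting material
12 | 4-hydroxy-2,3-diisopropoxy-4-isopropylcyclobut-2-en-1-one (racemic) | CC(C)OC1=C(OC(C)C)C(O)(C(C)C)C1=O | intermediate
13 | 3-isopropoxy-4-isopropylcyclobut-3-ene-1,2-dione | CC(C)OC1=C(C(C)C)C(=O)C1=O | intermediate
14 | [(5S,6S)-6-[3-(tert-butyldimethylsilyloxy)propyl]-6-methyl-5-(prop-1-en-2-yl)cyclohex-1-en-1-yl]lithium | C=C(C)[C@@H]1CCC=C([Li])[C@@]1(C)CCCO[Si](C)(C)C(C)(C)C | intermediate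
15 | 4-hydroxy-3-isopropoxy-2-isopropyl-4-[(5S,6S)-6-[3-(tert-butyldimethylsilyloxy)propyl]-6-methyl-5-(prop-1-en-2-yl)cyclohex-1-en-1-yl]cyclobut-2-en-1-one (both carbinol epimers) | C=C(C)[C@@H]1CCC=C(C2(O)C(OC(C)C)=C(C(C)C)C2=O)[C@@]1(C)CCCO[Si](C)(C)C(C)(C)C | intermediate
16 | (3Z)-4-hydroxy-3-isopropoxy-2-isopropyl-4-[(5S,6S)-6-[3-(tert-butyldimethylsilyloxy)propyl]-6-methyl-5-(prop-1-en-2-yl)cyclohex-1-en-1-yl]buta-1,3-dien-1-one | C=C(C)[C@@H]1CCC=C(/C(O)=C(OC(C)C)\C(C(C)C)=C=O)[C@@]1(C)CCCO[Si](C)(C)C(C)(C)C | intermediate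
17 | (5S,6S)-5-[3-(tert-butyldimethylsilyloxy)propyl]-4-hydroxy-3-isopropoxy-2-isopropyl-5-methyl-6-(prop-1-en-2-yl)-6,7,8,8a-tetrahydronaphthalen-1(5H)-one (C8a epimers) | C=C(C)[C@@H]1CCC2C(=O)C(C(C)C)=C(OC(C)C)C(O)=C2[C@@]1(C)CCCO[Si](C)(C)C(C)(C)C | intermediate
18 | (7S,8S)-8-[3-(tert-butyldimethylsilyloxy)propyl]-2-isopropoxy-3-isopropyl-8-methyl-7-(prop-1-en-2-yl)-5,6,7,8-tetrahydronaphthalene-1,4-diol | C=C(C)[C@@H]1CCc2c(O)c(C(C)C)c(OC(C)C)c(O)c2[C@@]1(C)CCCO[Si](C)(C)C(C)(C)C | intermediate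
19 | tert-butyl{3-[(1S,2S)-7-isopropoxy-6-isopropyl-5,8-dimethoxy-1-methyl-2-(prop-1-en-2-yl)-1,2,3,4-tetrahydronaphthalen-1-yl]propoxy}dimethylsilane | C=C(C)[C@@H]1CCc2c(OC)c(C(C)C)c(OC(C)C)c(OC)c2[C@@]1(C)CCCO[Si](C)(C)C(C)(C)C | intermediate
20 | (3S,4S)-4-[3-(tert-butyldimethylsilyloxy)propyl]-6-isopropoxy-7-isopropyl-5,8-dimethoxy-4-methyl-3-(prop-1-en-2-yl)-1,2,3,4-tetrahydronaphthalen-1-ol (C1 epimers) | C=C(C)[C@@H]1CC(O)c2c(OC)c(C(C)C)c(OC(C)C)c(OC)c2[C@@]1(C)CCCO[Si](C)(C)C(C)(C)C | intermediate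
21 | (3S,4S)-4-[3-(tert-butyldimethylsilyloxy)propyl]-6-isopropoxy-7-isopropyl-5,8-dimethoxy-4-methyl-3-(prop-1-en-2-yl)-3,4-dihydronaphthalen-1(2H)-one | C=C(C)[C@@H]1CC(=O)c2c(OC)c(C(C)C)c(OC(C)C)c(OC)c2[C@@]1(C)CCCO[Si](C)(C)C(C)(C)C | intermediate
22 | (3S,4S)-4-(3-hydroxypropyl)-6-isopropoxy-7-isopropyl-5,8-dimethoxy-4-methyl-3-(prop-1-en-2-yl)-3,4-dihydronaphthalen-1(2H)-one | C=C(C)[C@@H]1CC(=O)c2c(OC)c(C(C)C)c(OC(C)C)c(OC)c2[C@@]1(C)CCCO | intermediate
23 | 3-[(1S,2S)-7-isopropoxy-6-isopropyl-5,8-dimethoxy-1-methyl-4-oxo-2-(prop-1-en-2-yl)-1,2,3,4-tetrahydronaphthalen-1-yl]propanal | C=C(C)[C@@H]1CC(=O)c2c(OC)c(C(C)C)c(OC(C)C)c(OC)c2[C@@]1(C)CCC=O | intermediate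
24 | 3-[(1S,2S)-7-isopropoxy-6-isopropyl-5,8-dimethoxy-1-methyl-4-oxo-2-(prop-1-en-2-yl)-1,2,3,4-tetrahydronaphthalen-1-yl]propanoic acid | C=C(C)[C@@H]1CC(=O)c2c(OC)c(C(C)C)c(OC(C)C)c(OC)c2[C@@]1(C)CCC(=O)O | intermediate
25 | methyl 3-[(1S,2S)-7-isopropoxy-6-isopropyl-5,8-dimethoxy-1-methyl-4-oxo-2-(prop-1-en-2-yl)-1,2,3,4-tetrahydronaphthalen-1-yl]propanoate | C=C(C)[C@@H]1CC(=O)c2c(OC)c(C(C)C)c(OC(C)C)c(OC)c2[C@@]1(C)CCC(=O)OC | intermediate
26 | methyl 3-[(1S,2S)-7-isopropoxy-6-isopropyl-1-methyl-4,5,8-trioxo-2-(prop-1-en-2-yl)-1,2,3,4,5,8-hexahydronaphthalen-1-yl]propanoate | C=C(C)[C@@H]1CC(=O)C2=C(C(=O)C(OC(C)C)=C(C(C)C)C2=O)[C@@]1(C)CCC(=O)OC | intermediate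
27 | methyl 3-[(1S,2S)-7-hydroxy-6-isopropyl-1-methyl-4,5,8-trioxo-2-(prop-1-en-2-yl)-1,2,3,4,5,8-hexahydronaphthalen-1-yl]propanoate (CNP0308749.1) | C=C(C)[C@@H]1CC(=O)C2=C(C(=O)C(O)=C(C(C)C)C2=O)[C@@]1(C)CCC(=O)OC | target

**Step count**

Total: 14 steps. Longest linear sequence: 13 steps (steps 1–4 and 6–14, from 1); the squarate branch (step 5) joins at step 6.

**Steps most likely to fail**

Step 1. Enantioface discrimination may be poor, because an alkenyl Grignard reagent adding to an α-substituted enone can react through a ligand-free copper pathway and erode the enantiomeric purity. Fallback, from 1, 2 and 3: the same conjugate addition and trans allylation is run with CuBr·SMe2 alone, which should give the racemic trans ketone, that is 5 together with its mirror image (2R,3R)-2-allyl-2-methyl-3-(prop-1-en-2-yl)cyclohexan-1-one F1. The two are separated by preparative supercritical-fluid chromatography on amylose tris(3,5-dimethylphenylcarbamate), and the route is rejoined at 5.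

Step 9. The C7 cation may lose a proton to the C6–C7 styrene and be over-oxidised, or hydride abstraction may be slow because the three flanked alkoxy groups are twisted out of conjugation. Fallback, from 19: the side chain is finished first and the benzylic oxidation is done last by a radical pathway that avoids the cation.
- HF·pyridine should give 3-[(1S,2S)-7-isopropoxy-6-isopropyl-5,8-dimethoxy-1-methyl-2-(prop-1-en-2-yl)-1,2,3,4-tetrahydronaphthalen-1-yl]propan-1-ol F2.
- Dess–Martin periodinane should give the corresponding propanal F3.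
- Pinnick oxidation (NaClO2, NaH2PO4, 2-methylbut-2-ene) should give the corresponding propanoic acid F4.
- MeI and K2CO3 should give methyl 3-[(1S,2S)-7-isopropoxy-6-isopropyl-5,8-dimethoxy-1-methyl-2-(prop-1-en-2-yl)-1,2,3,4-tetrahydronaphthalen-1-yl]propanoate F5.
- C7 is then oxidised with t-BuOOH and catalytic dirhodium tetracaprolactamate Rh2(cap)4 (hydrogen-atom abstraction by tert-butylperoxyl radical), and the route is rejoined at 25.

Step 13. Electron transfer from the acyl-deactivated arene may be slow, and the oxidant may instead remove the isopropyl group to give an ortho-quinone or attack the isopropenyl group. Fallback, from 25: dealkylation comes first and the oxidation is then done on a phenol. BCl3 (CH2Cl2, −78 → 0 °C) should cleave the C12 isopropyl ether and the C14 methyl ether chelated to the C7 ketone, giving methyl 3-[(1S,2S)-5,7-dihydroxy-6-isopropyl-8-methoxy-1-methyl-4-oxo-2-(prop-1-en-2-yl)-1,2,3,4-tetrahydronaphthalen-1-yl]propanoate F6. Its para-methoxyphenol unit is oxidised with PhI(OAc)2 in aqueous MeCN, with loss of methanol, directly to the hydroxyquinone; this replaces steps 13 and 14 and rejoins the route at 27.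

Further compounds
F1 | step 1 | (2R,3R)-2-allyl-2-methyl-3-(prop-1-en-2-yl)cyclohexan-1-one | C=C(C)[C@H]1CCCC(=O)[C@]1(C)CC=C
F2 | step 9 | 3-[(1S,2S)-7-isopropoxy-6-isopropyl-5,8-dimethoxy-1-methyl-2-(prop-1-en-2-yl)-1,2,3,4-tetrahydronaphthalen-1-yl]propan-1-ol | C=C(C)[C@@H]1CCc2c(OC)c(C(C)C)c(OC(C)C)c(OC)c2[C@@]1(C)CCCO
F3 | step 9 | 3-[(1S,2S)-7-isopropoxy-6-isopropyl-5,8-dimethoxy-1-methyl-2-(prop-1-en-2-yl)-1,2,3,4-tetrahydronaphthalen-1-yl]propanal | C=C(C)[C@@H]1CCc2c(OC)c(C(C)C)c(OC(C)C)c(OC)c2[C@@]1(C)CCC=O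
F4 | step 9 | 3-[(1S,2S)-7-isopropoxy-6-isopropyl-5,8-dimethoxy-1-methyl-2-(prop-1-en-2-yl)-1,2,3,4-tetrahydronaphthalen-1-yl]propanoic acid | C=C(C)[C@@H]1CCc2c(OC)c(C(C)C)c(OC(C)C)c(OC)c2[C@@]1(C)CCC(=O)O
F5 | step 9 | methyl 3-[(1S,2S)-7-isopropoxy-6-isopropyl-5,8-dimethoxy-1-methyl-2-(prop-1-en-2-yl)-1,2,3,4-tetrahydronaphthalen-1-yl]propanoate | C=C(C)[C@@H]1CCc2c(OC)c(C(C)C)c(OC(C)C)c(OC)c2[C@@]1(C)CCC(=O)OC
F6 | step 13 | methyl 3-[(1S,2S)-5,7-dihydroxy-6-isopropyl-8-methoxy-1-methyl-4-oxo-2-(prop-1-en-2-yl)-1,2,3,4-tetrahydronaphthalen-1-yl]propanoate | C=C(C)[C@@H]1CC(=O)c2c(O)c(C(C)C)c(O)c(OC)c2[C@@]1(C)CCC(=O)OC
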